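**Plan**

- Retrosynthesis: the C7–O benzoate is removed last, then the two Si–O bonds of a diisopropylsilylene spanning O7 and O6, and then the carbocycle is cut at C1–C6, C2–C3 and C4–C5 in one operation.
- Enabling feature: in the ring C1(C7H2OBz)=C2–C3=C4–C5(OBz)–C6(OH) these cuts leave a propargyl unit (C7, C1, C2), acetylene (C3, C4) and an E-enediol (C5, C6). O7 and O6 stand 1,3 to each other, so one silicon atom can tie them into a six-membered 1,3-dioxa-2-silinane fused to the cyclohexadiene at C1–C6.
- Forward, chain assembly: (Z)-butenediol is benzoylated and ozonised to 2-oxoethyl benzoate. Its enol benzoate is brought to the E geometry, cleaved to the E enolate and silylated with chloro(propargyloxy)diisopropylsilane, which joins O7–Si–O6 and gives the tethered 1,7-enyne.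
- Forward, ring formation: a cationic Rh(I)/chiral bisphosphine [2+2+2] reaction with acetylene closes the siladioxane and the carbocycle together; HF·pyridine then frees the 1,3-diol and the primary alcohol is benzoylated.
- Stereochemistry: C6 comes from ligand-controlled face selection at the enol-ether alkene and C5 from suprafacial addition to the E alkene (E gives 5,6-trans). The E geometry is secured at the crystalline dibenzoate and carried on with retention.

Key step: step 6

Assumption: enolisation of 2-oxoethyl benzoate is taken to favour the Z (cis-dioxygenated) enol derivative, as is usual for α-oxygenated aldehydes, so the E isomer is obtained by equilibration and crystallisation at the dibenzoate stage.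

Assumption: the ligand enantiomer that gives the (5R,6R) series is meant; the sense of induction cannot be predicted for this substrate, and one calibration run settles the choice.

**Route**

Step 1
Reactants: 1 (Z)-but-2-ene-1,4-diol
Product: 2 (Z)-but-2-ene-1,4-diyl dibenzoate
Conditions: BzCl (2.2 equiv), Et3N, DMAP (cat.), CH2Cl2, 0 °C to rt
Reagents that add atoms: benzoyl chloride, O=C(Cl)c1ccccc1
Why: DMAP-catalysed esterification (nucleophilic acyl substitution) of both primary allylic alcohols should be clean, and the Z alkene is untouched and serves only as a masked pair of aldehydes.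

Step 2
Reactants: 2 (Z)-but-2-ene-1,4-diyl dibenzoate
Product: 4 2-oxoethyl benzoate, via secondary ozonide 3 (not isolated)
Conditions: O3, CH2Cl2, −78 °C; then Me2S, −78 °C to rt
Reagents that add atoms: ozone, [O-][O+]=O
Why: Ozonolysis with reductive work-up (Criegee mechanism) should cleave the symmetrical alkene into two molecules of the α-benzoyloxy aldehyde, and benzoate esters are inert to ozone and dimethyl sulfide at low temperature.

Step 3
Reactants: 4 2-oxoethyl benzoate
Product: 6 (E)-ethene-1,2-diyl dibenzoate, via (Z)-ethene-1,2-diyl dibenzoate 5 (not isolated)
Conditions: BzCl, Et3N, DMAP (cat.), CH2Cl2, 0 °C to rt; then PhSSPh (cat.), hν, benzene, rt, with crystallisation of the E isomer (mother liquor re-equilibrated)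
Reagents that add atoms: benzoyl chloride, O=C(Cl)c1ccccc1
Why: Enol ester formation by O-benzoylation of the amine-generated enolate is eased by the acidifying α-benzoyloxy group, and because this acylation is not expected to favour E, the geometry is corrected here on the robust symmetrical dibenzoates by reversible thiyl-radical addition (radical E/Z isomerisation), which feeds the centrosymmetric E isomer that should be the less soluble one.

Step 4
Reactants: 7 prop-2-yn-1-ol; 8 dichlorodi(propan-2-yl)silane
Product: 9 chlorodi(propan-2-yl)(prop-2-yn-1-yloxy)silane
Conditions: 8 (1.2 equiv), Et3N, CH2Cl2, −78 to 0 °C, slow addition of 7; filtration under Ar, bulb-to-bulb distillation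
Reagents that add atoms: none
Why: Mono-alcoholysis of a dialkyldichlorosilane (nucleophilic substitution at silicon) should stop after one chloride, because the alkoxychlorosilane is more hindered and less electrophilic than the dichloride and the alcohol is added slowly to an excess of silane.

Step 5
Reactants: 6 (E)-ethene-1,2-diyl dibenzoate; 9 chlorodi(propan-2-yl)(prop-2-yn-1-yloxy)silane
Product: 11 (E)-2-{[di(propan-2-yl)(prop-2-yn-1-yloxy)silyl]oxy}ethenyl benzoate, via potassium (E)-2-(benzoyloxy)ethenolate 10 (not isolated)
Conditions: KOtBu (1.0 equiv), THF, −78 to −40 °C; then 9, −78 to 0 °C; filtration through Et3N-deactivated silica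
Reagents that add atoms: none
Why: Alkoxide cleavage of an enol ester (House–Duhamel enolate generation) should release the potassium enolate with retention of the double-bond geometry, the symmetry of 6 making both esters equivalent and the by-product an inert ester, and O-silylation of this hard enolate by the chlorosilane then fixes the E enediol as the mixed silyl enol ether.

Step 6
Reactants: 11 (E)-2-{[di(propan-2-yl)(prop-2-yn-1-yloxy)silyl]oxy}ethenyl benzoate; 12 acetylene
Product: 13 (8R,8aR)-2,2-di(propan-2-yl)-8,8a-dihydro-4H-1,3,2-benzodioxasilin-8-yl benzoate (the O7,O6-diisopropylsilylene of the (5R,6R)-diene-diol 5-benzoate)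
Conditions: [Rh(cod)2]BF4 (5 mol %), the appropriate H8-BINAP enantiomer (5 mol %), pre-activated with H2; 12 (1 atm), (CH2Cl)2, rt, slow addition of 11; filtration through neutral alumina
Reagents that add atoms: none
Why: Proposed new method: the cationic Rh(I)/bisphosphine fragment should bind the alkyne and the tethered enol-ether alkene of 11 and undergo oxidative cyclisation to a rhodacyclopentene (C1–C6), acetylene then inserts (C2–C3) and reductive elimination forms C4–C5; the closest known reactions are cationic Rh(I)/chiral-bisphosphine [2+2+2] cycloadditions of tethered 1,6-enynes with alkynes and of diynes with enol ethers, whereas a 1,7-enyne with an O–Si–O tether and an enediol alkene has not been used. The six-membered 1,3-dioxa-2-silinane closes in the oxidative cyclisation by C–C bond formation between the alkyne carbon C1 and the alkene carbon C6 (helped by the long Si–O bonds and the gem-diisopropyl groups), and the carbocycle closes as a metal-templated [2+2+2] assembly completed by the C4–C5 reductive elimination. C6 is set when the chiral ligand selects the enantioface of the enol-ether alkene in the oxidative cyclisation, and C5 follows from it because the alkene adds suprafacially, so the E geometry becomes the 5,6-trans relationship. The step needs the cross-reaction to outrun acetylene cyclotrimerisation and a single regiochemistry, both supplied by the tether, which makes the first C–C bond intramolecular and fixes C1–C6; it also needs the diene to survive without loss of benzoic acid or silanol to an arene, for which the non-coordinating counter-ion, room temperature and a neutral work-up are chosen.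

Step 7
Reactants: 13 (8R,8aR)-2,2-di(propan-2-yl)-8,8a-dihydro-4H-1,3,2-benzodioxasilin-8-yl benzoate
Product: 14 (1R,6R)-6-hydroxy-5-(hydroxymethyl)cyclohexa-2,4-dien-1-yl benzoate
Conditions: HF·pyridine, pyridine, THF, 0 °C
Reagents that add atoms: none
Why: Fluoride-induced cleavage of both Si–O bonds (silylene deprotection) under pyridine-buffered, non-basic conditions should leave the allylic benzoate in place, without migration to the neighbouring hydroxyl or elimination, and does not touch either stereocentre.

Step 8
Reactants: 14 (1R,6R)-6-hydroxy-5-(hydroxymethyl)cyclohexa-2,4-dien-1-yl benzoate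
Product: 15 [(5R,6R)-5-(benzoyloxy)-6-hydroxycyclohexa-1,3-dien-1-yl]methyl benzoate
Conditions: BzCl (1.05 equiv), 2,4,6-collidine, CH2Cl2, −40 °C
Reagents that add atoms: benzoyl chloride, O=C(Cl)c1ccccc1
Why: Kinetically selective acylation of the primary over the more hindered secondary allylic alcohol (collidine-mediated benzoylation at low temperature) with one equivalent of acid chloride should give the target without touching C6–OH or the stereocentres.

**Compound list**

1 | (Z)-but-2-ene-1,4-diol | OC/C=C\CO | starting material
2 | (Z)-but-2-ene-1,4-diyl dibenzoate | O=C(OC/C=C\COC(=O)c1ccccc1)c1ccccc1 | intermediate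
3 | (1,2,4-trioxolane-3,5-diyl)bis(methylene) dibenzoate (secondary ozonide, cis/trans mixture) | O=C(OCC1OOC(COC(=O)c2ccccc2)O1)c1ccccc1 | intermediate
4 | 2-oxoethyl benzoate | O=CCOC(=O)c1ccccc1 | intermediate
5 | (Z)-ethene-1,2-diyl dibenzoate | O=C(O/C=C\OC(=O)c1ccccc1)c1ccccc1 | intermediate
6 | (E)-ethene-1,2-diyl dibenzoate | O=C(O/C=C/OC(=O)c1ccccc1)c1ccccc1 | intermediate
7 | prop-2-yn-1-ol | C#CCO | starting material
8 | dichlorodi(propan-2-yl)silane | CC(C)[Si](Cl)(Cl)C(C)C | starting material
9 | chlorodi(propan-2-yl)(prop-2-yn-1-yloxy)silane | C#CCO[Si](Cl)(C(C)C)C(C)C | intermediate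
10 | potassium (E)-2-(benzoyloxy)ethen-1-olate | [K+].[O-]/C=C/OC(=O)c1ccccc1 | intermediate
11 | (E)-2-{[di(propan-2-yl)(prop-2-yn-1-yloxy)silyl]oxy}ethenyl benzoate | C#CCO[Si](C(C)C)(C(C)C)O/C=C/OC(=O)c1ccccc1 | intermediate
12 | acetylene | C#C | starting material
13 | (8R,8aR)-2,2-di(propan-2-yl)-8,8a-dihydro-4H-1,3,2-benzodioxasilin-8-yl benzoate | CC(C)[Si]1(C(C)C)OCC2=CC=C[C@@H](OC(=O)c3ccccc3)[C@@H]2O1 | intermediate
14 | (1R,6R)-6-hydroxy-5-(hydroxymethyl)cyclohexa-2,4-dien-1-yl benzoate | OCC1=CC=C[C@@H](OC(=O)c2ccccc2)[C@@H]1O | intermediate
15 | [(5R,6R)-5-(benzoyloxy)-6-hydroxycyclohexa-1,3-dien-1-yl]methyl benzoate | O=C(OCC1=CC=C[C@@H](OC(=O)c2ccccc2)[C@@H]1O)c1ccccc1 | target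

**Step count**

Total: 8 steps. Longest linear sequence: 7 steps (steps 1, 2, 3, 5, 6, 7, 8); step 4 is a one-step side branch.

**Steps most likely to fail**

Step 6 (key step). The cationic rhodium centre may fail to engage the electron-rich, 1,2-disubstituted enol-ether alkene, so that acetylene is merely cyclotrimerised. The rhodacycle may also collapse by β-oxygen elimination, the diene may aromatise by loss of benzoic acid or silanol, and the face selection may be poor. The fallback uses known chemistry: a thermal [4+2] cycloaddition/cycloreversion and a resolution replace the catalytic [2+2+2]. It sets out from 6 and 8 and comes back at 13. The known alcohol 6-(hydroxymethyl)-2H-pyran-2-one F1 is monosilylated with 8 (Et3N, as in step 4) to the chlorosilane 6-({[chlorodi(propan-2-yl)silyl]oxy}methyl)-2H-pyran-2-one F2. The enolate 10, generated from 6 as in step 5, is trapped with F2 to give the tethered pyranone (E)-2-({di(propan-2-yl)[(2-oxo-2H-pyran-6-yl)methoxy]silyl}oxy)ethenyl benzoate F3. Heating F3 in toluene (110–140 °C, BHT) should bring about the intramolecular Diels–Alder reaction of the pyranone diene (C6 and C3) with the E alkene to the bridged 2-oxabicyclo[2.2.2]oct-5-en-3-one lactone F4, whose endo and exo forms converge. F4 extrudes CO2 by retro-[4+2] in the same flask and should give racemic 13, that is 13 together with its enantiomer (8S,8aS)-2,2-di(propan-2-yl)-8,8a-dihydro-4H-1,3,2-benzodioxasilin-8-yl benzoate F5; the 5,6-trans relationship again follows from suprafacial addition to the E alkene. The racemate is separated by preparative chromatography on a chiral stationary phase and the (8R,8aR) enantiomer continues as 13.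

Step 3. The benzoylation may deliver almost only the Z isomer, the radical equilibration may also rest far on the Z side, or the two isomers may co-crystallise, so that too little E dibenzoate is harvested. The fallback sets the geometry by an elimination instead of by enolate acylation; it sets out from 4 and comes back at 6. Benzoyl bromide adds to the aldehyde 4 (cat. ZnBr2, CH2Cl2, 0 °C; acyl halide addition to an aldehyde) to give the α-bromoalkyl ester 1-bromoethane-1,2-diyl dibenzoate F6. DBU then removes HBr in an E2 elimination whose antiperiplanar transition state, with the two benzoyloxy groups anti, should lead to the E isomer 6 under kinetic control.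

Step 5. Silylation of the enolate by the hindered alkoxychlorosilane may be slower than loss of enolate geometry and intermolecular benzoyl transfer on warming, and the mixed silyl ketal may hydrolyse during isolation. The fallback makes the two Si–O bonds in the reverse order; it sets out from 6 and 8 and comes back at 11. The enolate 10, generated as before, is quenched at −78 °C with an excess of the far more electrophilic dichlorosilane 8 to give (E)-2-{[chlorodi(propan-2-yl)silyl]oxy}ethenyl benzoate F7. The excess of 8 is removed in vacuo and F7 is treated in the same flask with prop-2-yn-1-ol 7 and imidazole, which closes the second Si–O bond and should give 11 without chromatography on silica.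

Further compounds
F1 | step 6 | 6-(hydroxymethyl)-2H-pyran-2-one | O=C1C=CC=C(CO)O1
F2 | step 6 | 6-({[chlorodi(propan-2-yl)silyl]oxy}methyl)-2H-pyran-2-one | O=C1C=CC=C(CO[Si](Cl)(C(C)C)C(C)C)O1
F3 | step 6 | (E)-2-({di(propan-2-yl)[(2-oxo-2H-pyran-6-yl)methoxy]silyl}oxy)ethenyl benzoate | O=C1C=CC=C(CO[Si](C(C)C)(C(C)C)O/C=C/OC(=O)c2ccccc2)O1
F4 | step 6 | intramolecular Diels–Alder adduct of F3, a bridged 2-oxabicyclo[2.2.2]oct-5-en-3-one lactone fused to the 2,2-di(propan-2-yl)-1,3-dioxa-2-silinane and carrying the benzoate (endo/exo mixture, configuration not specified) | O=C1OC23CO[Si](C(C)C)(C(C)C)OC2C(OC(=O)c2ccccc2)C1C=C3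
F5 | step 6 | (8S,8aS)-2,2-di(propan-2-yl)-8,8a-dihydro-4H-1,3,2-benzodioxasilin-8-yl benzoate | CC(C)[Si]1(C(C)C)OCC2=CC=C[C@H](OC(=O)c3ccccc3)[C@H]2O1
F6 | step 3 | 1-bromoethane-1,2-diyl dibenzoate (racemic) | O=C(OCC(Br)OC(=O)c1ccccc1)c1ccccc1
F7 | step 5 | (E)-2-{[chlorodi(propan-2-yl)silyl]oxy}ethenyl benzoate | CC(C)[Si](Cl)(O/C=C/OC(=O)c1ccccc1)C(C)C
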